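Numbering: each half is numbered as a phthalide (C1 lactone C=O, C3 butylidene carbon, C3a–C7a carbocycle); the half with sp3 C3a′/C7a′ is primed. The cyclobutane is C6–C7–C3a′–C7a′. C6–C7 is also a bond of ring A and C7 sits next to the C7a=C3a alkene, so cyclobutane plus ring A form a bicyclo[4.2.0]oct-2-ene, the retron of a cycloocta-1,3,5-triene 6π closure.
Retrosynthesis: open lactone B (O–C3′, alkynoic acid cycloisomerisation) and lactone A (C7a–C1/O–C1, carbonylative lactonisation of a 2-acyl enol triflate); cut C6–C7 (retro-6π) to an eight-membered triene; refold it through C3a–C6 to a cyclobutene (retro-4π); remove C4–C5 as acetylene (enone [2+2]); cut C7–C3a′ and C6–C7a′ (Diels–Alder).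
Forward: ring B is present in the starting cyclohexenone; a Diels–Alder reaction on C3a′=C7a′ makes both quaternary carbons and a second six-membered ring; acetylene photocycloaddition adds C4–C5 as a cyclobutene; heating moves the four-membered ring onto C6–C7 and creates ring A; lactone A and then lactone B are closed last.
Stereochemistry: C3a′/C7a′ from the catalyst-controlled suprafacial Diels–Alder reaction; C6/C7 from the disrotatory closure (cis) and its thermodynamic preference for ring A anti to ring B; both (Z)-butylidenes from the lactonisations.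

Key step: step 9

The enantiomer of the ligand in step 4 is chosen to give the C3a′/C7a′ configuration drawn.

Step 1
Reactants: 1 3-ethoxycyclohex-2-en-1-one
Product: 2 3-ethoxy-2-iodocyclohex-2-en-1-one
Conditions: N-iodosuccinimide, MeCN, 0 °C to rt
Reagents that add atoms: N-iodosuccinimide, O=C1CCC(=O)N1I
Why: Electrophilic α-iodination of a vinylogous ester, whose enol ether makes C2 the only nucleophilic carbon, so the halogenation should be regiospecific.

Step 2
Reactants: 2 3-ethoxy-2-iodocyclohex-2-en-1-one; 3 pent-1-yne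
Product: 5 2-iodo-3-(pent-1-yn-1-yl)cyclohex-2-en-1-one, via tertiary propargylic alcohol 4 (not isolated)
Conditions: 3, n-BuLi, THF, −78 °C; add 2, −78 to 0 °C; then 2 M HCl, rt
Reagents that add atoms: water, O
Why: Stork–Danheiser transposition: lithium pentynylide adds 1,2 to the vinylogous ester carbonyl, and aqueous acid collapses the carbinol to the transposed enone with loss of ethanol.

Step 3
Reactants: 5 2-iodo-3-(pent-1-yn-1-yl)cyclohex-2-en-1-one
Product: 6 tert-butyl 6-oxo-2-(pent-1-yn-1-yl)cyclohex-1-ene-1-carboxylate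
Conditions: PdCl2(PPh3)2 (5 mol %), CO (5 bar), t-BuOH, i-Pr2NEt, 80 °C
Reagents that add atoms: carbon monoxide, [C-]#[O+]; tert-butanol, CC(C)(C)O
Why: Palladium-catalysed alkoxycarbonylation of an α-iodoenone (oxidative addition, CO insertion, alcoholysis of the acyl-palladium) installs the ester carbon that becomes C1′.

Step 4
Reactants: 6 tert-butyl 6-oxo-2-(pent-1-yn-1-yl)cyclohex-1-ene-1-carboxylate; 7 (E)-1-methoxy-3-(trimethylsilyloxy)buta-1,3-diene
Product: 8 tert-butyl 1-methoxy-8-oxo-4a-(pent-1-yn-1-yl)-3-(trimethylsilyloxy)-1,4,4a,5,6,7,8,8a-octahydronaphthalene-8a-carboxylate (cis-fused, ester cis to pentynyl, C1 epimers)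
Conditions: Cu(OTf)2 (10 mol %), t-Bu-box (11 mol %) of the required handedness, 4 Å MS, CH2Cl2, −40 to −20 °C; Et3N quench, plug of Et3N-deactivated silica
Reagents that add atoms: none
Why: Lewis-acid-catalysed Diels–Alder reaction: two-point binding of the β-keto ester to the chiral copper bis(oxazoline) complex activates the tetrasubstituted alkene and shields one face, the slim alkynyl group keeps C3a′ accessible, the nucleophilic CH2 terminus of the diene bonds to C3a′ (β to ketone and ester), and suprafacial addition sets C3a′ and C7a′ cis in one enantiomeric series.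

Step 5
Reactants: 8 the Diels–Alder adduct
Product: 10 tert-butyl 3-oxo-4a-(pent-1-yn-1-yl)-8-(trifluoromethylsulfonyloxy)-3,4,4a,5,6,8a-hexahydronaphthalene-8a-carboxylate, via enol triflate silyl enol ether 9 (not isolated)
Conditions: KN(SiMe3)2, THF, −78 °C; PhNTf2; then 1 M HCl, THF, 0 °C
Reagents that add atoms: N-phenylbis(trifluoromethanesulfonimide), O=S(=O)(N(c1ccccc1)S(=O)(=O)C(F)(F)F)C(F)(F)F
Why: While the ring A ketone is masked as its silyl enol ether the C7′ ketone is the only enolisable one, so kinetic enolate O-triflation is site-specific, and dilute acid then unmasks the enone by silyl enol ether hydrolysis and β-elimination of methanol.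

Step 6
Reactants: 10 the enone enol triflate
Product: 11 tert-butyl 3-oxo-4a-(pent-1-yn-1-yl)-3,4,4a,5,6,8a-hexahydronaphthalene-8a-carboxylate
Conditions: Pd(OAc)2 (5 mol %), PPh3 (10 mol %), HCO2H, n-Bu3N, DMF, 60 °C
Reagents that add atoms: none
Why: Palladium-catalysed formate reduction of an enol triflate (hydride delivery by decarboxylation, reductive elimination) gives the C6′=C7′ alkene, whose position is fixed because C7a′ is quaternary.

Step 7
Reactants: 11 the enone; 12 acetylene
Product: 13 tert-butyl 3-oxo-4a-(pent-1-yn-1-yl)-2a,3,4,4a,5,6,8a,8b-octahydrocyclobuta[a]naphthalene-8a-carboxylate (cis-fused cyclobutene, both faces possible)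
Conditions: C2H2 (saturated), CH2Cl2, −40 °C, hν (365 nm)
Reagents that add atoms: none
Why: Enone–alkyne [2+2] photocycloaddition through the enone triplet adds C4–C5 as a cis-fused cyclobutene; the two centres it creates (C3a, C6) become sp2 again in step 9, so its facial course does not matter.

Step 8
Reactants: 13 the cyclobutene ketone
Product: 14 tert-butyl 4a-(pent-1-yn-1-yl)-3-(trimethylsilyloxy)-2a,4a,5,6,8a,8b-hexahydrocyclobuta[a]naphthalene-8a-carboxylate
Conditions: LiN(i-Pr)2, THF, −78 °C; Me3SiCl, Et3N; pentane filtration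
Reagents that add atoms: chlorotrimethylsilane, C[Si](C)(C)Cl
Why: Kinetic enolate formation at the CH2 group (C7) rather than at the strained ring-fusion methine (C3a), followed by O-silylation, turns the ketone into a bicyclo[4.2.0]octa-2,7-diene.

Step 9
Reactants: 14 the silyl enol ether
Product: 17 tert-butyl 5-oxo-4a-(pent-1-yn-1-yl)-3,4,4a,4b,5,8,8a,8b-octahydrobiphenylene-8b-carboxylate, via cyclooctatriene 15 (not isolated), via silyl dienol ether 16 (not isolated)
Conditions: toluene (degassed), 140 °C, sealed tube; then 1 M HCl, THF, 0 °C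
Reagents that add atoms: none
Why: Heating opens the cyclobutene of the bicyclo[4.2.0]octa-2,7-diene (C3a–C6 cleaved, a 4π electrocyclic ring-opening assisted by the siloxydiene) to the all-cis cycloocta-1,3,5-triene 15, whose termini C6 and C7 then join in a thermal six-electron disrotatory electrocyclisation to the bicyclo[4.2.0]octa-2,4-diene 16; mild acid hydrolyses the silyl dienol ether with γ-protonation to the conjugated enone 17. The closest known reaction type is the thermal valence isomerisation of bicyclo[4.2.0]octa-2,7-dienes through cycloocta-1,3,5-trienes to bicyclo[4.2.0]octa-2,4-dienes, which is downhill because cyclobutene strain is exchanged for a conjugated diene. The one new bond, C6–C7, closes two rings at once, the cyclobutane (C6, C7, C3a′, C7a′) and the six-membered ring A, both by transannular 6π disrotatory closure across the eight-membered ring. Disrotation places H6 and H7 cis; their sense relative to C3a′/C7a′ is set under thermodynamic control, because the closure is reversible at this temperature, and ring A should settle anti to ring B on the cyclobutane face that carries only the slim alkynyl and ester groups (cis-anti-cis 6-4-6). The step needs ring-opening to outrun desilylation and hydrogen shifts and the equilibrium to lie on the bicyclic side: the two quaternary carbons leave no sp3 C–H in the eight-membered ring and, as 7,8-disubstitution does in cyclooctatrienes generally, favour the folded bicyclic form.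

Step 10
Reactants: 17 the bicyclic enone; 18 pentanoyl chloride
Product: 19 tert-butyl 5-oxo-6-pentanoyl-4a-(pent-1-yn-1-yl)-3,4,4a,4b,5,6,7,8,8a,8b-decahydrobiphenylene-8b-carboxylate (C6 epimers and enol)
Conditions: LiBH(s-Bu)3, THF, −78 °C; MgBr2·OEt2; cannulate into 18 (2 equiv), −78 °C; AcOH
Reagents that add atoms: none
Why: Reductive acylation: conjugate hydride addition to the β-unsubstituted cyclohexenone gives the regiodefined enolate (C7a–O, C3a), whose magnesium form is C-acylated by the acid chloride to put the pentanoyl carbon C3 on C3a.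

Step 11
Reactants: 19 the β-diketone
Product: 20 tert-butyl 6-pentanoyl-4a-(pent-1-yn-1-yl)-5-(trifluoromethylsulfonyloxy)-3,4,4a,4b,7,8,8a,8b-octahydrobiphenylene-8b-carboxylate
Conditions: Tf2O, i-Pr2NEt, CH2Cl2, −78 °C
Reagents that add atoms: trifluoromethanesulfonic anhydride, O=S(=O)(OS(=O)(=O)C(F)(F)F)C(F)(F)F
Why: O-triflation of the enolised β-diketone at the ring carbonyl (the endocyclic enol is the favoured tautomer of 2-acylcyclohexanones) gives the ring-locked (Z)-β-triflyloxy enone.

Step 12
Reactants: 20 the β-triflyloxy enone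
Product: 21 tert-butyl ester with unit A complete: (Z)-3-butylidene-4,5,6,7-tetrahydrophthalide fused through C6–C7a′ and C7–C3a′ to the cyclobutane; ring B cyclohexene carries C3a′ pent-1-ynyl and C7a′ CO2t-Bu
Conditions: PdCl2(PPh3)2 (5 mol %), CO (1 atm), Et3N, DMF, 70 °C
Reagents that add atoms: carbon monoxide, [C-]#[O+]
Why: Palladium-catalysed carbonylative lactonisation: CO insertion into the alkenyl–palladium bond gives an acyl-palladium that is captured by the enol oxygen of the neighbouring butyl ketone, closing the butenolide as the thermodynamically preferred (Z)-butylidene.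

Step 13
Reactants: 21 the tert-butyl ester
Product: 23 target dimer CNP0371639.2, via carboxylic acid 22 (not isolated)
Conditions: CF3CO2H, CH2Cl2, 0 °C; evaporate; AgNO3 (10 mol %), acetone, rt
Reagents that add atoms: none
Why: Acidolysis of the tert-butyl ester followed by silver-catalysed 5-exo-dig cycloisomerisation of the γ-alkynoic acid (anti oxymetalation, then protodemetalation) gives the (Z)-γ-butylidene lactone, with ring closure favoured by the two quaternary carbons.

Compound list
1 | 3-ethoxycyclohex-2-en-1-one | CCOC1=CC(=O)CCC1 | starting material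
2 | 3-ethoxy-2-iodocyclohex-2-en-1-one | CCOC1=C(I)C(=O)CCC1 | intermediate
3 | pent-1-yne | CCCC#C | starting material
4 | 3-ethoxy-2-iodo-1-(pent-1-yn-1-yl)cyclohex-2-en-1-ol (racemic, formed as its lithium alkoxide) | CCCC#CC1(O)CCCC(OCC)=C1I | intermediate
5 | 2-iodo-3-(pent-1-yn-1-yl)cyclohex-2-en-1-one | CCCC#CC1=C(I)C(=O)CCC1 | intermediate
6 | tert-butyl 6-oxo-2-(pent-1-yn-1-yl)cyclohex-1-ene-1-carboxylate | CCCC#CC1=C(C(=O)OC(C)(C)C)C(=O)CCC1 | intermediate
7 | (E)-1-methoxy-3-(trimethylsilyloxy)buta-1,3-diene | CO/C=C/C(=C)O[Si](C)(C)C | starting material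
8 | tert-butyl 1-methoxy-8-oxo-4a-(pent-1-yn-1-yl)-3-(trimethylsilyloxy)-1,4,4a,5,6,7,8,8a-octahydronaphthalene-8a-carboxylate (cis-fused; C1 epimers) | O=C1CCC[C@@]2(C#CCCC)CC(O[Si](C)(C)C)=CC(OC)[C@@]12C(=O)OC(C)(C)C | intermediate
9 | tert-butyl 1-methoxy-4a-(pent-1-yn-1-yl)-8-(trifluoromethylsulfonyloxy)-3-(trimethylsilyloxy)-1,4,4a,5,6,8a-hexahydronaphthalene-8a-carboxylate | FC(F)(F)S(=O)(=O)OC1=CCC[C@@]2(C#CCCC)CC(O[Si](C)(C)C)=CC(OC)[C@@]12C(=O)OC(C)(C)C | intermediate
10 | tert-butyl 3-oxo-4a-(pent-1-yn-1-yl)-8-(trifluoromethylsulfonyloxy)-3,4,4a,5,6,8a-hexahydronaphthalene-8a-carboxylate | FC(F)(F)S(=O)(=O)OC1=CCC[C@@]2(C#CCCC)CC(=O)C=C[C@@]12C(=O)OC(C)(C)C | intermediate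
11 | tert-butyl 3-oxo-4a-(pent-1-yn-1-yl)-3,4,4a,5,6,8a-hexahydronaphthalene-8a-carboxylate | C1=CCC[C@@]2(C#CCCC)CC(=O)C=C[C@@]12C(=O)OC(C)(C)C | intermediate
12 | acetylene | C#C | starting material
13 | tert-butyl 3-oxo-4a-(pent-1-yn-1-yl)-2a,3,4,4a,5,6,8a,8b-octahydrocyclobuta[a]naphthalene-8a-carboxylate (C2a/C8b cis, face unassigned) | C1=CCC[C@@]2(C#CCCC)CC(=O)C3C=CC3[C@@]12C(=O)OC(C)(C)C | intermediate
14 | tert-butyl 4a-(pent-1-yn-1-yl)-3-(trimethylsilyloxy)-2a,4a,5,6,8a,8b-hexahydrocyclobuta[a]naphthalene-8a-carboxylate | C1=CCC[C@@]2(C#CCCC)C=C(O[Si](C)(C)C)C3C=CC3[C@@]12C(=O)OC(C)(C)C | intermediate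
15 | tert-butyl (5E,7Z,9Z)-4a-(pent-1-yn-1-yl)-6-(trimethylsilyloxy)-3,4,4a,10a-tetrahydrobenzo[8]annulene-10a-carboxylate | C1=CCC[C@@]2(C#CCCC)/C=C(O[Si](C)(C)C)\C=C/C=C\[C@@]12C(=O)OC(C)(C)C | intermediate
16 | tert-butyl 4a-(pent-1-yn-1-yl)-5-(trimethylsilyloxy)-3,4,4a,4b,8a,8b-hexahydrobiphenylene-8b-carboxylate | C1=CCC[C@@]2(C#CCCC)[C@@H]3C(O[Si](C)(C)C)=CC=C[C@@H]3[C@@]12C(=O)OC(C)(C)C | intermediate
17 | tert-butyl 5-oxo-4a-(pent-1-yn-1-yl)-3,4,4a,4b,5,8,8a,8b-octahydrobiphenylene-8b-carboxylate | C1=CCC[C@@]2(C#CCCC)[C@@H]3C(=O)C=CC[C@@H]3[C@@]12C(=O)OC(C)(C)C | intermediate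
18 | pentanoyl chloride | CCCCC(=O)Cl | starting material
19 | tert-butyl 5-oxo-6-pentanoyl-4a-(pent-1-yn-1-yl)-3,4,4a,4b,5,6,7,8,8a,8b-decahydrobiphenylene-8b-carboxylate (C6 epimers, enolised) | C1=CCC[C@@]2(C#CCCC)[C@@H]3C(=O)C(C(=O)CCCC)CC[C@@H]3[C@@]12C(=O)OC(C)(C)C | intermediate
20 | tert-butyl 6-pentanoyl-4a-(pent-1-yn-1-yl)-5-(trifluoromethylsulfonyloxy)-3,4,4a,4b,7,8,8a,8b-octahydrobiphenylene-8b-carboxylate | C1=CCC[C@@]2(C#CCCC)[C@@H]3C(OS(=O)(=O)C(F)(F)F)=C(C(=O)CCCC)CC[C@@H]3[C@@]12C(=O)OC(C)(C)C | intermediate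
21 | tert-butyl ester with lactone A closed: (Z)-3-butylidene tetrahydrophthalide unit bonded C6–C7a′ and C7–C3a′; C3a′ pent-1-ynyl, C7a′ CO2t-Bu, C6′=C7′ | CCC/C=C1\OC(=O)C2=C1CC[C@H]1[C@@H]2[C@]2(C#CCCC)CCC=C[C@]12C(=O)OC(C)(C)C | intermediate
22 | the corresponding C7a′ carboxylic acid | CCC/C=C1\OC(=O)C2=C1CC[C@H]1[C@@H]2[C@]2(C#CCCC)CCC=C[C@]12C(=O)O | intermediate
23 | CNP0371639.2, the (Z,Z′) ligustilide dimer joined C6–C7a′ and C7–C3a′ | CCC/C=C1\OC(=O)C2=C1CC[C@H]1[C@@H]2[C@]23CCC=C[C@]12C(=O)O/C3=C\CCC | target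

Total step count: 13. Longest linear sequence: 13 steps, from 1.

The three steps most likely to fail are steps 4, 7 and 9.

Step 4 may suffer from poor turnover or loss of facial control on the crowded tetrasubstituted alkene, or from a stepwise addition that strays to the alkyne terminus. The fallback sets out from 6: an uncatalysed Diels–Alder reaction with the more nucleophilic 1-(dimethylamino)-3-(tert-butyldimethylsilyloxy)buta-1,3-diene (toluene, 60 °C) should give the racemic amino silyl enol ether F1. KN(SiMe3)2 and PhNTf2 then give the racemic enol triflate F2, and dilute HCl removes dimethylamine and the silyl group. The racemic enone triflate is separated on a chiral stationary phase from the unwanted enantiomer F3, and the route is rejoined at 10.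

Step 7 may fail because unimolecular photorearrangement of the 4-vinyl-type enone, or energy wasting by the nearby alkyne, outruns bimolecular capture by sparingly soluble acetylene. The fallback sets out from 11: irradiation in a large excess of (E)-1,2-dichloroethene as alkene partner should give the dichlorocyclobutane F4, and reductive vicinal dechlorination with Zn dust in refluxing EtOH gives the cyclobutene; the route is rejoined at 13.

Step 9 may fail through desilylation or decomposition at the temperature needed for ring-opening, or through an unfavourable triene/bicycle balance in the silyl ether series. The fallback sets out from 13: the ketone itself is heated (xylene, 160 °C) to open the cyclobutene to the cycloocta-2,4-dienone F5. Catalytic KOt-Bu in t-BuOH then brings about a polar transannular 1,6-conjugate addition of the C7 enolate to C6, and protonation of the extended enolate gives the enone; the route is rejoined at 17.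

Further compounds
F1 | step 4 | racemic tert-butyl 1-(dimethylamino)-8-oxo-4a-(pent-1-yn-1-yl)-3-(tert-butyldimethylsilyloxy)-1,4,4a,5,6,7,8,8a-octahydronaphthalene-8a-carboxylate (one enantiomer drawn) | O=C1CCC[C@@]2(C#CCCC)CC(O[Si](C)(C)C(C)(C)C)=CC(N(C)C)[C@@]12C(=O)OC(C)(C)C
F2 | step 4 | racemic C8 enol triflate of F1 (one enantiomer drawn) | FC(F)(F)S(=O)(=O)OC1=CCC[C@@]2(C#CCCC)CC(O[Si](C)(C)C(C)(C)C)=CC(N(C)C)[C@@]12C(=O)OC(C)(C)C
F3 | step 4 | enantiomer of 10 | FC(F)(F)S(=O)(=O)OC1=CCC[C@]2(C#CCCC)CC(=O)C=C[C@]12C(=O)OC(C)(C)C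
F4 | step 7 | tert-butyl 1,2-dichloro-3-oxo-4a-(pent-1-yn-1-yl)-1,2,2a,3,4,4a,5,6,8a,8b-decahydrocyclobuta[a]naphthalene-8a-carboxylate | C1=CCC[C@@]2(C#CCCC)CC(=O)C3C(Cl)C(Cl)C3[C@@]12C(=O)OC(C)(C)C
F5 | step 9 | tert-butyl (7Z,9Z)-6-oxo-4a-(pent-1-yn-1-yl)-3,4,4a,5,6,10a-hexahydrobenzo[8]annulene-10a-carboxylate | C1=CCC[C@@]2(C#CCCC)CC(=O)/C=C\C=C/[C@@]12C(=O)OC(C)(C)C
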